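**Plan**

- Retrosynthesis: the two O-benzyl groups and the C2–O bond of ring B (phenol from an aryl pinacol boronate) are removed first. Ring B (the methyl benzoate ring: C1 CO2CH3, C2 OH, C3 CH3, C4 O-acyl, C5 H, C6 CH3) is then cut at C1–C6 and C2–C3, and last the enol ester C–O bond between ring A and a pyrone.
- Enabling feature: C3 to C6 of ring B carry CH3, O-acyl, H and CH3, which are exactly the substituents on C3 to C6 of 4-hydroxy-3,6-dimethyl-2-pyrone. C1–C2 is a propiolate two-carbon unit whose C2 oxygen can be carried through as boron.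
- Forward: ring A is taken from 2,6-dihydroxy-4-methylbenzoic acid and dressed to a mono-benzyl isophthalic acid, which is esterified with the pyrone. Ring B then forms on the pyrone by [4+2] cycloaddition with a borylpropiolate and loss of CO2; C–B oxidation and hydrogenolysis finish the synthesis.
- Stereochemistry: the target has no stereocentre. What must be controlled is the regiochemistry of the cycloaddition and the site of two O-alkylations.

Key step: step 10

Remark: 2,6-dihydroxy-4-methylbenzoic acid is assumed to be purchasable; because it is symmetric, the formylation that introduces the second carboxyl carbon of ring A can give only one isomer.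

**Route**

Step 1
Reactants: 1 4-hydroxy-6-methyl-2H-pyran-2-one
Product: 3 4-hydroxy-6-methyl-3-[(phenylsulfanyl)methyl]-2H-pyran-2-one, via 6-methyl-3-methylidenepyran-2,4-dione 2 (not isolated)
Conditions: (CH2O)n, PhSH, piperidine (cat.), AcOH (cat.), EtOH, 60 °C
Reagents that add atoms: formaldehyde (used as paraformaldehyde), C=O; thiophenol, Sc1ccccc1
Why: Knoevenagel condensation of formaldehyde at the acidic C3 position gives the 3-methylidene dione 2, which thiophenol should capture by thia-Michael addition before a second pyrone can add; this three-component coupling is the usual detour for C3-monoalkylation of 4-hydroxy-2-pyrones.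

Step 2
Reactants: 3 4-hydroxy-6-methyl-3-[(phenylsulfanyl)methyl]-2H-pyran-2-one
Product: 4 4-hydroxy-3,6-dimethyl-2H-pyran-2-one
Conditions: Raney Ni, EtOH, 60 °C
Reagents that add atoms: none
Why: Raney Ni desulfurization (hydrogenolysis of the activated C–S bond) should leave the C3 methyl group, the C–S bond being cleaved much faster than the vinylogous acid ring is reduced.

Step 3
Reactants: 5 2,6-dihydroxy-4-methylbenzoic acid
Product: 6 benzyl 2,6-dihydroxy-4-methylbenzoate
Conditions: BnBr, KHCO3, DMF, rt
Reagents that add atoms: benzyl bromide, BrCc1ccccc1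
Why: Hydrogen carbonate deprotonates only the carboxylic acid, so SN2 alkylation of the carboxylate with benzyl bromide should give the benzyl ester and leave both chelated phenols free.

Step 4
Reactants: 6 benzyl 2,6-dihydroxy-4-methylbenzoate
Product: 8 benzyl 3-formyl-2,6-dihydroxy-4-methylbenzoate, via iminium chloride 7 (not isolated)
Conditions: POCl3, DMF, MeCN, 0 °C to rt; then H2O
Reagents that add atoms: N,N-dimethylformamide, CN(C)C=O; water, O
Why: Vilsmeier–Haack formylation should attack the resorcinol-type ring at C3, which is ortho to one hydroxyl, para to the other and meta to the ester; C3 and C5 are equivalent by symmetry, so hydrolysis of iminium salt 7 can give only one aldehyde.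

Step 5
Reactants: 8 benzyl 3-formyl-2,6-dihydroxy-4-methylbenzoate
Product: 9 benzyl 3-formyl-2-hydroxy-6-methoxy-4-methylbenzoate
Conditions: MeI (1.1 equiv), K2CO3 (1.1 equiv), acetone, rt
Reagents that add atoms: iodomethane, CI
Why: Williamson etherification with limiting base and MeI should go to the C6 hydroxyl, which is para to the formyl group and has only one ortho substituent, whereas the C2 hydroxyl is hydrogen-bonded to the aldehyde and shielded by two ortho carbonyl groups.

Step 6
Reactants: 9 benzyl 3-formyl-2-hydroxy-6-methoxy-4-methylbenzoate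
Product: 10 benzyl 2-(benzyloxy)-3-formyl-6-methoxy-4-methylbenzoate
Conditions: BnBr, K2CO3, DMF, 60 °C
Reagents that add atoms: benzyl bromide, BrCc1ccccc1
Why: Williamson benzylation of the remaining hindered but acidic phenol should proceed under forcing carbonate/DMF conditions, no other nucleophilic site being left.

Step 7
Reactants: 10 benzyl 2-(benzyloxy)-3-formyl-6-methoxy-4-methylbenzoate
Product: 11 2-(benzyloxy)-3-[(benzyloxy)carbonyl]-4-methoxy-6-methylbenzoic acid
Conditions: NaClO2, NaH2PO4, 2-methyl-2-butene, t-BuOH/H2O, rt
Reagents that add atoms: sodium chlorite, [Na+].[O-]Cl=O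
Why: Pinnick oxidation should convert the hindered aryl aldehyde to the acid under buffered conditions, with 2-methyl-2-butene scavenging HOCl so that the electron-rich ring is not chlorinated and the benzyl groups are untouched.

Step 8
Reactants: 11 2-(benzyloxy)-3-[(benzyloxy)carbonyl]-4-methoxy-6-methylbenzoic acid; 4 4-hydroxy-3,6-dimethyl-2H-pyran-2-one
Product: 13 3,6-dimethyl-2-oxo-2H-pyran-4-yl 2-(benzyloxy)-3-[(benzyloxy)carbonyl]-4-methoxy-6-methylbenzoate, via acid chloride 12 (not isolated)
Conditions: (COCl)2, DMF (cat.), CH2Cl2, 0 °C to rt, evaporate; then 4, Et3N, DMAP (cat.), CH2Cl2, 0 °C to rt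
Reagents that add atoms: none
Why: Oxalyl chloride with catalytic DMF gives acid chloride 12, and the 4-hydroxyl of pyrone 4, a vinylogous carboxylic acid, should be O-acylated as its ammonium salt under DMAP catalysis (nucleophilic acyl substitution), the C3 methyl group occupying the position to which the acyl group could otherwise migrate.

Step 9
Reactants: 14 methyl prop-2-ynoate (methyl propiolate); 15 2-isopropoxy-4,4,5,5-tetramethyl-1,3,2-dioxaborolane
Product: 18 methyl 3-(4,4,5,5-tetramethyl-1,3,2-dioxaborolan-2-yl)prop-2-ynoate, via lithium acetylide 16 (not isolated), via lithium alkynylborate 17 (not isolated)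
Conditions: LiN(SiMe3)2, THF, −78 °C; 15, −78 °C; HCl in Et2O, −78 °C to rt; used without aqueous work-up
Reagents that add atoms: none
Why: This is the standard alkynylboronate synthesis (borylation of a lithium acetylide, then anhydrous acid cleavage of the isopropoxy ligand of ate complex 17); the low temperature should preserve the lithiated ynoate 16 and the water-free quench should avoid protodeboronation.

Step 10
Reactants: 13 3,6-dimethyl-2-oxo-2H-pyran-4-yl 2-(benzyloxy)-3-[(benzyloxy)carbonyl]-4-methoxy-6-methylbenzoate; 18 methyl 3-(4,4,5,5-tetramethyl-1,3,2-dioxaborolan-2-yl)prop-2-ynoate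
Product: 20 methyl 4-({2-(benzyloxy)-3-[(benzyloxy)carbonyl]-4-methoxy-6-methylbenzoyl}oxy)-3,6-dimethyl-2-(4,4,5,5-tetramethyl-1,3,2-dioxaborolan-2-yl)benzoate, via bicyclic lactone 19 (not isolated)
Conditions: 18 (3 equiv), dry mesitylene, 150 °C, sealed tube
Reagents that add atoms: none
Why: The pyrone diene C3=C4–C5=C6 of 13 should add across the triple bond of 18 in a thermal [4+2] cycloaddition to give the bridged lactone 19, which at the same temperature expels CO2 by retro-[4+2] fragmentation and so delivers the benzene ring of 20. The closest known reaction is the Diels–Alder/retro-Diels–Alder union of 2-pyrones with alkynyl pinacol boronates to give aryl boronates. Ring B closes by an intermolecular cycloaddition that forms C1–C6 and C2–C3 in one event (four pyrone carbons plus two alkyne carbons), and aromatisation by loss of the O1–C2 bridge is the driving force. The two bridgehead stereocentres of 19 are transient and vanish on aromatisation, so no stereocontrol is needed. The selectivity required is regiochemical: pyrone C3 carries the largest HOMO coefficient (it is β to the 4-acyloxy donor and is the terminus remote from the ring oxygen) and should bond to the boron-bearing carbon, the β-carbon of the ynoate with the largest LUMO coefficient, because the ester is a far stronger acceptor than the oxygen-damped boron; this places CO2CH3 para to the acyloxy group and boron on C2. The C3 methyl group blocks O-to-C acyl migration, and the benzyl ether and benzyl ester are inert under neutral thermal conditions.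

Step 11
Reactants: 20 methyl 4-({2-(benzyloxy)-3-[(benzyloxy)carbonyl]-4-methoxy-6-methylbenzoyl}oxy)-3,6-dimethyl-2-(4,4,5,5-tetramethyl-1,3,2-dioxaborolan-2-yl)benzoate
Product: 21 methyl 4-({2-(benzyloxy)-3-[(benzyloxy)carbonyl]-4-methoxy-6-methylbenzoyl}oxy)-2-hydroxy-3,6-dimethylbenzoate
Conditions: NaBO3·4H2O, THF/H2O, rt
Reagents that add atoms: sodium perborate (NaBO3·4H2O, dimeric peroxoborate), [Na+].[Na+].O[B-]1(O)OO[B-](O)(O)OO1
Why: Oxidation of an aryl boronate: perborate adds to boron, the aryl group shifts from boron to oxygen and the borate is hydrolysed to the phenol; the mildly basic medium at room temperature should spare the hindered diaryl ester, the benzyl ester and the methyl ester.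

Step 12
Reactants: 21 methyl 4-({2-(benzyloxy)-3-[(benzyloxy)carbonyl]-4-methoxy-6-methylbenzoyl}oxy)-2-hydroxy-3,6-dimethylbenzoate
Product: 22 methyl 4-[(3-carboxy-2-hydroxy-4-methoxy-6-methylbenzoyl)oxy]-2-hydroxy-3,6-dimethylbenzoate (CNP0265145.0)
Conditions: H2 (1 atm), Pd/C, EtOAc, rt
Reagents that add atoms: none
Why: Hydrogenolysis over Pd/C should cleave the benzyl ether and the benzyl ester in one operation, while the aryl ester link, the methyl ester and the methyl ether are inert.

**Compound list**

1 | 4-hydroxy-6-methyl-2H-pyran-2-one | Cc1cc(O)cc(=O)o1 | starting material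
2 | 6-methyl-3-methylidenepyran-2,4-dione | C=C1C(=O)C=C(C)OC1=O | intermediate
3 | 4-hydroxy-6-methyl-3-[(phenylsulfanyl)methyl]-2H-pyran-2-one | Cc1cc(O)c(CSc2ccccc2)c(=O)o1 | intermediate
4 | 4-hydroxy-3,6-dimethyl-2H-pyran-2-one | Cc1cc(O)c(C)c(=O)o1 | intermediate
5 | 2,6-dihydroxy-4-methylbenzoic acid | Cc1cc(O)c(C(=O)O)c(O)c1 | starting material
6 | benzyl 2,6-dihydroxy-4-methylbenzoate | Cc1cc(O)c(C(=O)OCc2ccccc2)c(O)c1 | intermediate
7 | N-({3-[(benzyloxy)carbonyl]-2,4-dihydroxy-6-methylphenyl}methylidene)-N-methylmethanaminium chloride | Cc1cc(O)c(C(=O)OCc2ccccc2)c(O)c1C=[N+](C)C.[Cl-] | intermediate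
8 | benzyl 3-formyl-2,6-dihydroxy-4-methylbenzoate | Cc1cc(O)c(C(=O)OCc2ccccc2)c(O)c1C=O | intermediate
9 | benzyl 3-formyl-2-hydroxy-6-methoxy-4-methylbenzoate | Cc1cc(OC)c(C(=O)OCc2ccccc2)c(O)c1C=O | intermediate
10 | benzyl 2-(benzyloxy)-3-formyl-6-methoxy-4-methylbenzoate | Cc1cc(OC)c(C(=O)OCc2ccccc2)c(OCc2ccccc2)c1C=O | intermediate
11 | 2-(benzyloxy)-3-[(benzyloxy)carbonyl]-4-methoxy-6-methylbenzoic acid | Cc1cc(OC)c(C(=O)OCc2ccccc2)c(OCc2ccccc2)c1C(=O)O | intermediate
12 | benzyl 2-(benzyloxy)-3-(chlorocarbonyl)-6-methoxy-4-methylbenzoate | Cc1cc(OC)c(C(=O)OCc2ccccc2)c(OCc2ccccc2)c1C(=O)Cl | intermediate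
13 | 3,6-dimethyl-2-oxo-2H-pyran-4-yl 2-(benzyloxy)-3-[(benzyloxy)carbonyl]-4-methoxy-6-methylbenzoate | Cc1cc(OC(=O)c2c(C)cc(OC)c(C(=O)OCc3ccccc3)c2OCc4ccccc4)c(C)c(=O)o1 | intermediate
14 | methyl prop-2-ynoate | C#CC(=O)OC | starting material
15 | 2-isopropoxy-4,4,5,5-tetramethyl-1,3,2-dioxaborolane | CC(C)OB1OC(C)(C)C(C)(C)O1 | starting material
16 | methyl 3-lithioprop-2-ynoate | [Li]C#CC(=O)OC | intermediate
17 | lithium (3-methoxy-3-oxoprop-1-yn-1-yl)(propan-2-yloxy)(pinacolato)borate | [Li+].COC(=O)C#C[B-]1(OC(C)C)OC(C)(C)C(C)(C)O1 | intermediate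
18 | methyl 3-(4,4,5,5-tetramethyl-1,3,2-dioxaborolan-2-yl)prop-2-ynoate | COC(=O)C#CB1OC(C)(C)C(C)(C)O1 | intermediate
19 | methyl 5-({2-(benzyloxy)-3-[(benzyloxy)carbonyl]-4-methoxy-6-methylbenzoyl}oxy)-1,4-dimethyl-3-oxo-8-(4,4,5,5-tetramethyl-1,3,2-dioxaborolan-2-yl)-2-oxabicyclo[2.2.2]octa-5,7-diene-7-carboxylate (racemic) | CC12OC(=O)C(C)(C(OC(=O)c3c(C)cc(OC)c(C(=O)OCc4ccccc4)c3OCc5ccccc5)=C1)C(B3OC(C)(C)C(C)(C)O3)=C2C(=O)OC | intermediate
20 | methyl 4-({2-(benzyloxy)-3-[(benzyloxy)carbonyl]-4-methoxy-6-methylbenzoyl}oxy)-3,6-dimethyl-2-(4,4,5,5-tetramethyl-1,3,2-dioxaborolan-2-yl)benzoate | COC(=O)c1c(C)cc(OC(=O)c2c(C)cc(OC)c(C(=O)OCc3ccccc3)c2OCc4ccccc4)c(C)c1B5OC(C)(C)C(C)(C)O5 | intermediate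
21 | methyl 4-({2-(benzyloxy)-3-[(benzyloxy)carbonyl]-4-methoxy-6-methylbenzoyl}oxy)-2-hydroxy-3,6-dimethylbenzoate | COC(=O)c1c(C)cc(OC(=O)c2c(C)cc(OC)c(C(=O)OCc3ccccc3)c2OCc4ccccc4)c(C)c1O | intermediate
22 | methyl 4-[(3-carboxy-2-hydroxy-4-methoxy-6-methylbenzoyl)oxy]-2-hydroxy-3,6-dimethylbenzoate | COC(=O)c1c(C)cc(OC(=O)c2c(C)cc(OC)c(C(=O)O)c2O)c(C)c1O | target

**Count and risks**

Total step count: 12. Longest linear sequence: 9 steps (steps 3 to 8, then 10 to 12, from compound 5).

Steps most likely to fail:

1. Step 10. The alkyne may add in the opposite orientation, so that boron ends next to C6, or the borylpropiolate may oligomerise at the temperature the cycloaddition needs. The fallback buys ring B instead of building it. It sets out from acid 11, which is converted into chloride 12 as in step 8. Chloride 12 is used to acylate purchased methyl 2,4-dihydroxy-3,6-dimethylbenzoate (COC(=O)c1c(C)cc(O)c(C)c1O) with Et3N and catalytic DMAP in CH2Cl2 at 0 °C to rt. Only the 4-hydroxyl should react, because the 2-hydroxyl is hydrogen-bonded to the ester carbonyl and lies between two substituents. The product is phenol 21, where the route is rejoined for step 12. This fallback makes no new compound (F0).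

2. Step 9. The lithiated ynoate may decompose before it is borylated, or the electron-poor C(sp)–B bond may be protonolysed during quench and isolation. The fallback avoids the organolithium and any protic quench. It sets out from methyl propiolate 14, which is stannylated without base by Bu3SnOMe (neat, rt, methanol removed under vacuum) to methyl 3-(tributylstannyl)prop-2-ynoate F1. Tin–boron exchange with BCl3 in CH2Cl2 at −78 °C should give methyl 3-(dichloroboranyl)prop-2-ynoate F2. F2 is not isolated but treated with 2,3-dimethyl-2,3-bis(trimethylsilyloxy)butane, which closes the dioxaborolane with loss of chlorotrimethylsilane. The result is boronate 18, and the route is rejoined at step 10.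

3. Step 5. The methylation may fail to discriminate between the two chelated hydroxyls, or may run on to the dimethyl ether. The fallback exchanges the order of the two operations, so that symmetry and a directing hydroxyl decide the sites instead of chelation. It sets out from diol 6, which is monomethylated (MeI 1.0 equiv, K2CO3, acetone, rt) to benzyl 2-hydroxy-6-methoxy-4-methylbenzoate F3. Either hydroxyl gives the same ether, and the remaining one stays chelated to the ester. F3 is then formylated only ortho to its free hydroxyl with MgCl2, Et3N and paraformaldehyde in MeCN at reflux (magnesium phenoxide-directed ortho-formylation). This gives aldehyde 9, and the route is rejoined at step 6.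

**Further compounds**

F0 | step 10 | none | none
F1 | step 9 | methyl 3-(tributylstannyl)prop-2-ynoate | CCCC[Sn](CCCC)(CCCC)C#CC(=O)OC
F2 | step 9 | methyl 3-(dichloroboranyl)prop-2-ynoate | COC(=O)C#CB(Cl)Cl
F3 | step 5 | benzyl 2-hydroxy-6-methoxy-4-methylbenzoate | COc1cc(C)cc(O)c1C(=O)OCc1ccccc1
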